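**Plan**

Retrosynthesis: the two MOM ethers are removed first, then ring C is cut at O1–C8a, which turns ring A back into the para-quinol of a 4-hydroxybenzyl group. Next come C3–C4 (enolate benzylation), the carboxyl carbon on the ring B benzylic position (one-carbon homologation of an aldehyde) and C5'–CMe2 (Claisen rearrangement of the O4' prenyl ether).
Forward: ring B is built on 2,3,4-trihydroxybenzaldehyde (O4-prenylation, MOM and methyl ethers, Claisen, homologation), joined to ring A by the C3–C4 alkylation, and ring C is closed last while ring A is re-aromatised in the same flask.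
Enabling feature: the 7-hydroxyl of ring A is para to C4a, so ring A can travel as a plain 4-hydroxybenzyl unit. Oxidising it to the para-quinol puts a hydroxyl on C4a and makes C8a a dienone β-carbon six atoms from the C2 hydroxyl.
Stereochemistry: the only stereocentre, C3 (R), is set by face-selective alkylation of the Z-enolate of an (R)-4-benzyl-2-oxazolidinone imide and is not touched afterwards.

Key step: step 14

Notation and assumption: ArB = 2-methoxy-3,4-bis(methoxymethoxy)-5-(2-methylbut-3-en-2-yl)phenyl. The oxa-Michael adduct of the key step and its trifluoroacetate are assumed to form as cis-fused diastereomer pairs, so their ring-fusion centres (C4a, C8a) are left undefined in the SMILES; aromatisation erases them.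

**Route**

Step 1
Reactants: 1 2,3,4-trihydroxybenzaldehyde; 2 prenyl bromide (1-bromo-3-methylbut-2-ene)
Product: 3 2,3-dihydroxy-4-[(3-methylbut-2-en-1-yl)oxy]benzaldehyde
Conditions: NaHCO3, DMF, 40 °C
Reagents that add atoms: none
Why: Williamson etherification under weak-base control: NaHCO3 ionises only the 4-hydroxyl (para to the formyl group, most acidic, not hydrogen-bonded), so SN2 alkylation by the allylic bromide should occur at O4 and leave O2 and O3 free.

Step 2
Reactants: 3 2,3-dihydroxy-4-[(3-methylbut-2-en-1-yl)oxy]benzaldehyde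
Product: 4 2-hydroxy-3-(methoxymethoxy)-4-[(3-methylbut-2-en-1-yl)oxy]benzaldehyde
Conditions: MeOCH2Cl (1.1 equiv), i-Pr2NEt, CH2Cl2, 0 °C → rt
Reagents that add atoms: chloromethyl methyl ether, COCCl
Why: Williamson-type alkylation with MOMCl: the 2-hydroxyl is held in a hydrogen bond to the formyl oxygen and is the least nucleophilic site, so one equivalent of the chloride with an amine base should etherify the 3-hydroxyl alone.

Step 3
Reactants: 4 2-hydroxy-3-(methoxymethoxy)-4-[(3-methylbut-2-en-1-yl)oxy]benzaldehyde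
Product: 5 2-methoxy-3-(methoxymethoxy)-4-[(3-methylbut-2-en-1-yl)oxy]benzaldehyde
Conditions: MeI, K2CO3, DMF, 40 °C
Reagents that add atoms: iodomethane, CI
Why: Williamson methylation: K2CO3 in DMF ionises the remaining chelated phenol and MeI caps it, while the allyl ether and the acetal are inert to these conditions.

Step 4
Reactants: 5 2-methoxy-3-(methoxymethoxy)-4-[(3-methylbut-2-en-1-yl)oxy]benzaldehyde
Product: 7 4-hydroxy-2-methoxy-3-(methoxymethoxy)-5-(2-methylbut-3-en-2-yl)benzaldehyde, via Claisen dienone 6 (not isolated)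
Conditions: PhNEt2, 190 °C, sealed tube, argon
Reagents that add atoms: none
Why: aromatic Claisen rearrangement ([3,3]-sigmatropic shift): with C3 blocked by the MOM ether the prenyl unit can only be delivered, with allylic inversion, to C5, and tautomerisation of dienone 6 gives the phenol carrying the 1,1-dimethylallyl group, the basic solvent holding back acid-promoted cyclisation of the product.

Step 5
Reactants: 7 4-hydroxy-2-methoxy-3-(methoxymethoxy)-5-(2-methylbut-3-en-2-yl)benzaldehyde
Product: 8 2-methoxy-3,4-bis(methoxymethoxy)-5-(2-methylbut-3-en-2-yl)benzaldehyde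
Conditions: NaH, MeOCH2Cl, DMF, 0 °C → rt
Reagents that add atoms: chloromethyl methyl ether, COCCl
Why: Williamson etherification: NaH fully ionises the hindered but acidic phenol (para to the formyl group), and the small, reactive chloromethyl ether should still reach it.

Step 6
Reactants: 8 2-methoxy-3,4-bis(methoxymethoxy)-5-(2-methylbut-3-en-2-yl)benzaldehyde
Product: 10 (ArB)acetonitrile, via potassium N-formyl enamide 9 (not isolated)
Conditions: TosMIC, KOt-Bu, DME, −40 °C; then MeOH, reflux
Reagents that add atoms: p-toluenesulfonylmethyl isocyanide (TosMIC), Cc1ccc(cc1)S(=O)(=O)C[N+]#[C-]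
Why: Van Leusen reductive cyanation: the TosMIC anion adds to the aldehyde, the oxazoline formed opens to N-formyl enamide 9, and methanolysis removes the formyl group and expels sulfinate to give the nitrile with one more carbon.

Step 7
Reactants: 10 (ArB)acetonitrile
Product: 11 (ArB)acetic acid
Conditions: KOH, EtOH/H2O, reflux; then aq. KHSO4 to pH 4, 0 °C
Reagents that add atoms: water, O; potassium hydroxide, [K+].[OH-]
Why: alkaline nitrile hydrolysis through the primary amide: the MOM ethers, the methyl ether and the unactivated alkene tolerate hot hydroxide, and the acidification is kept at pH 4 and 0 °C to spare the acetals.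

Step 8
Reactants: 11 (ArB)acetic acid; 12 (R)-4-benzyl-2-oxazolidinone
Product: 14 (4R)-4-benzyl-3-[(ArB)acetyl]-1,3-oxazolidin-2-one, via mixed pivalic anhydride 13 (not isolated)
Conditions: t-BuCOCl, Et3N, THF, −20 → 0 °C; then LiCl, 12, 0 °C → rt
Reagents that add atoms: none
Why: N-acylation of the oxazolidinone through a mixed pivalic anhydride (LiCl/Et3N variant): the unhindered arylacetyl carbonyl of 13 is attacked in preference to the one shielded by the tert-butyl group.

Step 9
Reactants: 15 p-cresol
Product: 16 4-methylphenyl 2,2-dimethylpropanoate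
Conditions: t-BuCOCl, Et3N, DMAP (cat.), CH2Cl2, 0 °C → rt
Reagents that add atoms: pivaloyl chloride, CC(C)(C)C(Cl)=O
Why: DMAP-catalysed O-acylation of a phenol, giving an ester robust enough for radical bromination and enolate alkylation yet cleavable by hydride.

Step 10
Reactants: 16 4-methylphenyl 2,2-dimethylpropanoate
Product: 17 4-(bromomethyl)phenyl 2,2-dimethylpropanoate
Conditions: NBS, AIBN (cat.), PhCF3, 80 °C
Reagents that add atoms: N-bromosuccinimide, O=C1CCC(=O)N1Br
Why: Wohl–Ziegler benzylic bromination: the acyloxy group tempers the ring toward electrophilic bromination, so the radical chain should take one benzylic hydrogen.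

Step 11
Reactants: 14 (4R)-4-benzyl-3-[(ArB)acetyl]-1,3-oxazolidin-2-one; 17 4-(bromomethyl)phenyl 2,2-dimethylpropanoate
Product: 19 (4R)-4-benzyl-3-{(2R)-2-(ArB)-3-[4-(pivaloyloxy)phenyl]propanoyl}-1,3-oxazolidin-2-one, via sodium Z-enolate 18 (not isolated)
Conditions: NaN(SiMe3)2, THF, −78 °C; then 17, −78 → −40 °C; AcOH quench
Reagents that add atoms: none
Why: Evans asymmetric alkylation: NaN(SiMe3)2 gives the chelated Z-enolate 18, whose face on the side of the C4 benzyl group of the auxiliary is shielded, so the benzylic bromide adds to the opposite face and sets the future C3 as R, the hindered pivalate being left alone at low temperature.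

Step 12
Reactants: 19 (4R)-4-benzyl-3-{(2R)-2-(ArB)-3-[4-(pivaloyloxy)phenyl]propanoyl}-1,3-oxazolidin-2-one
Product: 20 4-[(2R)-3-hydroxy-2-(ArB)propyl]phenol
Conditions: LiBH4 (excess), MeOH, THF, 0 °C → rt
Reagents that add atoms: none
Why: reductive cleavage of the N-acyl oxazolidinone with LiBH4 (hydride addition to the exocyclic carbonyl) gives the primary alcohol and frees the auxiliary, the same reagent reduces the aryl pivalate to the phenol, and the stereocentre is no longer enolisable once the carbonyl is gone.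

Step 13
Reactants: 20 4-[(2R)-3-hydroxy-2-(ArB)propyl]phenol
Product: 22 4-hydroxy-4-[(2R)-3-hydroxy-2-(ArB)propyl]cyclohexa-2,5-dien-1-one, via peroxyquinol 21 (not isolated)
Conditions: KHSO5 (as 2KHSO5·KHSO4·K2SO4), NaHCO3, MeCN/H2O, rt; then aq. Na2S2O3
Reagents that add atoms: potassium peroxymonosulfate, [K+].[O-]S(=O)(=O)OO
Why: oxidative dearomatisation of a 4-alkylphenol by singlet oxygen (from bicarbonate-induced decomposition of KHSO5): the phenolate takes up oxygen at the para carbon to give hydroperoxide 21, which thiosulfate reduces to the para-quinol; the oxygen comes from outside, so the tethered alcohol cannot spirocyclise, and the terminal alkene has no allylic hydrogen for an ene reaction.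

Step 14
Reactants: 22 4-hydroxy-4-[(2R)-3-hydroxy-2-(ArB)propyl]cyclohexa-2,5-dien-1-one
Product: 26 (3R)-3-(ArB)chroman-7-ol, via cis-fused hydroxy enone 23 (not isolated), via tertiary trifluoroacetate 24 (not isolated), via aryl trifluoroacetate 25 (not isolated)
Conditions: K2CO3 (0.2 equiv), MeCN, rt; then pyridine, (CF3CO)2O, 0 °C → rt; then aq. NaHCO3/MeOH
Reagents that add atoms: none
Why: K2CO3 assists conjugate addition of the C2 hydroxyl to a dienone β-carbon of the para-quinol (the future C8a), which forms O1–C8a and gives the cis-fused 4a-hydroxy enone 23; trifluoroacetic anhydride and pyridine then acylate the tertiary C4a hydroxyl (24), the ester departs with loss of the C8a proton, the resulting cyclohexadienone tautomerises to the 7-phenol, and the phenol ester 25 formed with excess anhydride is cleaved in the bicarbonate work-up. The closest known reaction types are the intramolecular oxa-Michael addition of tethered alcohols to para-quinols and the dehydrative aromatisation of 4-hydroxycyclohex-2-enones. Ring C closes in a 6-exo-trig mode, while ring A is not closed but returned to the aromatic state. No lasting stereocentre is made: the two ring-fusion centres are transient and vanish on aromatisation, and C3, set in step 11, lies outside the reacting π system and bears no acidic hydrogen, so it is carried through unchanged. The selectivity needed is regiochemical, oxygen to C8a and not to C4a, and it is secured because C4a already holds the hydroxyl delivered by singlet oxygen, which leaves the two equivalent β-carbons as the only electrophilic sites within six-membered reach, attack on either converging on the same arene. Because no carbon migrates, the oxygen pattern can only be O1 at C8a and hydroxyl at C7, proton loss from C8a rather than from C4 is driven by aromatisation, and the MOM ethers and the terminal alkene are inert to carbonate and to the buffered anhydride.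

Step 15
Reactants: 26 (3R)-3-(ArB)chroman-7-ol
Product: 27 (3R)-3-[3,4-dihydroxy-2-methoxy-5-(2-methylbut-3-en-2-yl)phenyl]chroman-7-ol (CNP0167796.1)
Conditions: HCl (cat.), MeOH, 40 °C, argon
Reagents that add atoms: none
Why: acid-catalysed acetal cleavage (transacetalisation to dimethoxymethane in methanol): both MOM ethers should fall under conditions too mild to protonate the monosubstituted alkene or open the chroman, and C3 has no acidic hydrogen.

**Compound list**

1 | 2,3,4-trihydroxybenzaldehyde | O=Cc1ccc(O)c(O)c1O | starting material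
2 | prenyl bromide (1-bromo-3-methylbut-2-ene) | CC(C)=CCBr | starting material
3 | 2,3-dihydroxy-4-[(3-methylbut-2-en-1-yl)oxy]benzaldehyde | O=Cc1ccc(OCC=C(C)C)c(O)c1O | intermediate
4 | 2-hydroxy-3-(methoxymethoxy)-4-[(3-methylbut-2-en-1-yl)oxy]benzaldehyde | O=Cc1ccc(OCC=C(C)C)c(OCOC)c1O | intermediate
5 | 2-methoxy-3-(methoxymethoxy)-4-[(3-methylbut-2-en-1-yl)oxy]benzaldehyde | O=Cc1ccc(OCC=C(C)C)c(OCOC)c1OC | intermediate
6 | Claisen dienone: 2-methoxy-3-(methoxymethoxy)-5-(2-methylbut-3-en-2-yl)-4-oxocyclohexa-1(6),2-diene-1-carbaldehyde, racemic at C5 | O=CC1=CC(C(C)(C)C=C)C(=O)C(OCOC)=C1OC | intermediate (not isolated)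
7 | 4-hydroxy-2-methoxy-3-(methoxymethoxy)-5-(2-methylbut-3-en-2-yl)benzaldehyde | O=Cc1cc(C(C)(C)C=C)c(O)c(OCOC)c1OC | intermediate
8 | 2-methoxy-3,4-bis(methoxymethoxy)-5-(2-methylbut-3-en-2-yl)benzaldehyde | O=Cc1cc(C(C)(C)C=C)c(OCOC)c(OCOC)c1OC | intermediate
9 | potassium N-formyl enamide: potassium salt of N-{2-(ArB)-1-[(4-methylphenyl)sulfonyl]ethenyl}formamide, alkene geometry undefined | [K+].O=C[N-]C(=Cc1cc(C(C)(C)C=C)c(OCOC)c(OCOC)c1OC)S(=O)(=O)c2ccc(C)cc2 | intermediate (not isolated)
10 | [2-methoxy-3,4-bis(methoxymethoxy)-5-(2-methylbut-3-en-2-yl)phenyl]acetonitrile | N#CCc1cc(C(C)(C)C=C)c(OCOC)c(OCOC)c1OC | intermediate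
11 | [2-methoxy-3,4-bis(methoxymethoxy)-5-(2-methylbut-3-en-2-yl)phenyl]acetic acid | OC(=O)Cc1cc(C(C)(C)C=C)c(OCOC)c(OCOC)c1OC | intermediate
12 | (R)-4-benzyl-2-oxazolidinone | O=C1N[C@H](Cc2ccccc2)CO1 | starting material
13 | mixed pivalic anhydride: (ArB)acetic 2,2-dimethylpropanoic anhydride | CC(C)(C)C(=O)OC(=O)Cc1cc(C(C)(C)C=C)c(OCOC)c(OCOC)c1OC | intermediate (not isolated)
14 | (4R)-4-benzyl-3-[(ArB)acetyl]-1,3-oxazolidin-2-one | O=C1OC[C@@H](Cc2ccccc2)N1C(=O)Cc3cc(C(C)(C)C=C)c(OCOC)c(OCOC)c3OC | intermediate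
15 | p-cresol (4-methylphenol) | Cc1ccc(O)cc1 | starting material
16 | 4-methylphenyl 2,2-dimethylpropanoate | Cc1ccc(OC(=O)C(C)(C)C)cc1 | intermediate
17 | 4-(bromomethyl)phenyl 2,2-dimethylpropanoate | BrCc1ccc(OC(=O)C(C)(C)C)cc1 | intermediate
18 | sodium Z-enolate of imide 14 | [Na+].[O-]/C(=C\c1cc(C(C)(C)C=C)c(OCOC)c(OCOC)c1OC)N2C(=O)OC[C@H]2Cc3ccccc3 | intermediate (not isolated)
19 | (4R)-4-benzyl-3-{(2R)-2-(ArB)-3-[4-(pivaloyloxy)phenyl]propanoyl}-1,3-oxazolidin-2-one | O=C1OC[C@@H](Cc2ccccc2)N1C(=O)[C@H](Cc3ccc(OC(=O)C(C)(C)C)cc3)c4cc(C(C)(C)C=C)c(OCOC)c(OCOC)c4OC | intermediate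
20 | 4-[(2R)-3-hydroxy-2-(ArB)propyl]phenol | OC[C@H](Cc1ccc(O)cc1)c2cc(C(C)(C)C=C)c(OCOC)c(OCOC)c2OC | intermediate
21 | peroxyquinol: 4-hydroperoxy-4-[(2R)-3-hydroxy-2-(ArB)propyl]cyclohexa-2,5-dien-1-one | OC[C@H](CC1(OO)C=CC(=O)C=C1)c2cc(C(C)(C)C=C)c(OCOC)c(OCOC)c2OC | intermediate (not isolated)
22 | para-quinol: 4-hydroxy-4-[(2R)-3-hydroxy-2-(ArB)propyl]cyclohexa-2,5-dien-1-one | OC[C@H](CC1(O)C=CC(=O)C=C1)c2cc(C(C)(C)C=C)c(OCOC)c(OCOC)c2OC | intermediate (key-step precursor)
23 | cis-fused hydroxy enone: (3R)-4a-hydroxy-3-(ArB)-2,3,4,4a,8,8a-hexahydro-7H-chromen-7-one, both cis-fused diastereomers | O=C1C=CC2(O)C[C@H](c3cc(C(C)(C)C=C)c(OCOC)c(OCOC)c3OC)COC2C1 | intermediate (not isolated)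
24 | tertiary trifluoroacetate: 4a-O-trifluoroacetyl derivative of 23 | O=C1C=CC2(OC(=O)C(F)(F)F)C[C@H](c3cc(C(C)(C)C=C)c(OCOC)c(OCOC)c3OC)COC2C1 | intermediate (not isolated)
25 | aryl trifluoroacetate: (3R)-3-(ArB)chroman-7-yl trifluoroacetate | O=C(Oc1ccc2C[C@H](c3cc(C(C)(C)C=C)c(OCOC)c(OCOC)c3OC)COc2c1)C(F)(F)F | intermediate (not isolated)
26 | (3R)-3-[2-methoxy-3,4-bis(methoxymethoxy)-5-(2-methylbut-3-en-2-yl)phenyl]chroman-7-ol | Oc1ccc2C[C@H](c3cc(C(C)(C)C=C)c(OCOC)c(OCOC)c3OC)COc2c1 | intermediate (key-step product)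
27 | (3R)-3-[3,4-dihydroxy-2-methoxy-5-(2-methylbut-3-en-2-yl)phenyl]chroman-7-ol | C=CC(C)(C)c1cc([C@@H]2COc3cc(O)ccc3C2)c(OC)c(O)c1O | target

**Count and risks**

Total step count: 15. Longest linear sequence: 13 steps (steps 1–8 and 11–15, from 1); steps 9–10 form the ring A branch.

Step 14 (most likely to fail). The conjugate addition may reverse once the anhydride is added, so that the reopened primary alcohol is acylated, or the C4a ester may eliminate toward the C4 methylene and give a non-aromatic exocyclic diene. The fallback closes ring C at O1–C2 by Mitsunobu etherification; it sets out from imide 14 and comes back at 26. Commercial 4-methylresorcinol is pivaloylated twice to 4-methyl-1,3-phenylene bis(2,2-dimethylpropanoate) F1 and brominated (NBS, AIBN) to 4-(bromomethyl)-1,3-phenylene bis(2,2-dimethylpropanoate) F2. The sodium enolate 18 of 14 is alkylated with F2 to give (4R)-4-benzyl-3-{(2R)-2-(ArB)-3-[2,4-bis(pivaloyloxy)phenyl]propanoyl}-1,3-oxazolidin-2-one F3. LiBH4 reduces the imide and both aryl esters to 4-[(2R)-3-hydroxy-2-(ArB)propyl]benzene-1,3-diol F4. PPh3 and diisopropyl azodicarboxylate in THF then let the ortho hydroxyl displace the activated primary alcohol, which should give 26 directly.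

Step 13. Excess peroxymonosulfate may over-oxidise the electron-rich ring B or the quinol, the dearomatisation may stall, or the product may cyclise without control in the aqueous bicarbonate. The fallback masks the primary alcohol and uses PhI(OAc)2 with water as the oxygen source; it sets out from 20 and comes back at 22. Phenol 20 is silylated twice (t-BuMe2SiCl, imidazole) to tert-butyl{4-[(2R)-3-(tert-butyldimethylsilyloxy)-2-(ArB)propyl]phenoxy}dimethylsilane F5. K2CO3 in MeOH cleaves only the aryl silyl ether to give 4-[(2R)-3-(tert-butyldimethylsilyloxy)-2-(ArB)propyl]phenol F6. PhI(OAc)2 in MeCN/H2O at 0 °C should give 4-[(2R)-3-(tert-butyldimethylsilyloxy)-2-(ArB)propyl]-4-hydroxycyclohexa-2,5-dien-1-one F7, since the silyl ether cannot spirocyclise. Fluoride buffered with acetic acid (Bu4NF/AcOH, THF) then releases 22.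

Step 4. At 190 °C the prenyl group may be lost as isoprene, the product may undergo the abnormal Claisen rearrangement, or the new phenol may cyclise onto the alkene. The fallback installs the 1,1-dimethylallyl group by cross-coupling; it sets out from 1 and comes back at 8. Aldehyde 1 is etherified at O3 and O4 (MeOCH2Cl, i-Pr2NEt, the chelated 2-hydroxyl staying free) to 2-hydroxy-3,4-bis(methoxymethoxy)benzaldehyde F8 and methylated (MeI, K2CO3) to 2-methoxy-3,4-bis(methoxymethoxy)benzaldehyde F9. NBS in MeCN brominates C5, the position para to the methoxy group, to give 5-bromo-2-methoxy-3,4-bis(methoxymethoxy)benzaldehyde F10. A γ-selective Suzuki–Miyaura coupling with prenylboronic acid pinacol ester (Pd(OAc)2, bulky dialkylbiarylphosphine, K3PO4, aqueous THF) then gives 8.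

**Further compounds**

F1 | step 14 | 4-methyl-1,3-phenylene bis(2,2-dimethylpropanoate) | Cc1ccc(OC(=O)C(C)(C)C)cc1OC(=O)C(C)(C)C
F2 | step 14 | 4-(bromomethyl)-1,3-phenylene bis(2,2-dimethylpropanoate) | BrCc1ccc(OC(=O)C(C)(C)C)cc1OC(=O)C(C)(C)C
F3 | step 14 | (4R)-4-benzyl-3-{(2R)-2-(ArB)-3-[2,4-bis(pivaloyloxy)phenyl]propanoyl}-1,3-oxazolidin-2-one | O=C1OC[C@@H](Cc2ccccc2)N1C(=O)[C@H](Cc3ccc(OC(=O)C(C)(C)C)cc3OC(=O)C(C)(C)C)c4cc(C(C)(C)C=C)c(OCOC)c(OCOC)c4OC
F4 | step 14 | 4-[(2R)-3-hydroxy-2-(ArB)propyl]benzene-1,3-diol | OC[C@H](Cc1ccc(O)cc1O)c2cc(C(C)(C)C=C)c(OCOC)c(OCOC)c2OC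
F5 | step 13 | tert-butyl{4-[(2R)-3-(tert-butyldimethylsilyloxy)-2-(ArB)propyl]phenoxy}dimethylsilane | CC(C)(C)[Si](C)(C)OC[C@H](Cc1ccc(O[Si](C)(C)C(C)(C)C)cc1)c2cc(C(C)(C)C=C)c(OCOC)c(OCOC)c2OC
F6 | step 13 | 4-[(2R)-3-(tert-butyldimethylsilyloxy)-2-(ArB)propyl]phenol | CC(C)(C)[Si](C)(C)OC[C@H](Cc1ccc(O)cc1)c2cc(C(C)(C)C=C)c(OCOC)c(OCOC)c2OC
F7 | step 13 | 4-[(2R)-3-(tert-butyldimethylsilyloxy)-2-(ArB)propyl]-4-hydroxycyclohexa-2,5-dien-1-one | CC(C)(C)[Si](C)(C)OC[C@H](CC1(O)C=CC(=O)C=C1)c2cc(C(C)(C)C=C)c(OCOC)c(OCOC)c2OC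
F8 | step 4 | 2-hydroxy-3,4-bis(methoxymethoxy)benzaldehyde | O=Cc1ccc(OCOC)c(OCOC)c1O
F9 | step 4 | 2-methoxy-3,4-bis(methoxymethoxy)benzaldehyde | O=Cc1ccc(OCOC)c(OCOC)c1OC
F10 | step 4 | 5-bromo-2-methoxy-3,4-bis(methoxymethoxy)benzaldehyde | O=Cc1cc(Br)c(OCOC)c(OCOC)c1OC
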